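The numbers of this flask are those of an exercise, and the outcome is calculated.

At late times, while solid E is left, [Z] stands at the solubility 0.14 M and J + Z ⇌ Q + L sits at its equilibrium, so each flask can be reckoned as a climb towards that ceiling.

    E ⇌ Z, rate k1*(cs1 - [Z]) while solid is left; crystals form when [Z] > cs1 (cs1 = 0.14 M, k1 = 0.66 /min)
    J + Z ⇌ Q + L (K2 = 1.2, k2 = 0.94 /M/min)

- south-east: J 0.20 M; E 1.80 equiv; time 12 min
- north-east: J 0.20 M; E 1.80 equiv; time 6.0 min

- which of these there is most of at the end, counted by the J in it, south-east (J / Q)
- which of these there is most of at the end, counted by the J in it, north-east (J / Q)
- how much there is at the end of the one of these that leads, in percent of the J charged: south-east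
- how much there is at the end of the one of these that leads, in percent of the J charged: north-east

- E is a solid; its amount is given per volume of the solution
- at the start none of E is in solution
- run time (south-east): 12 min

Let x be the fraction of charged J turned into Q, with [Q] = [L]. At equilibrium the square of x over the unturned fraction equals 0.840, the constant 1.2 times the solubility over the charge 0.20 M, so the ceiling is 58.8%. With [Z] at the solubility, J falls at the pseudo-first-order rate 0.132 /min. An exponential climb with that initial slope and that ceiling halves its gap in the climb half-life 3.10 min. This reckoning starts the climb after a lag, taken as the dissolution lifetime 1.52 min. The time past the lag then counts 3.38 half-lives south-east and 1.45 north-east.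

The charge of E does not enter while solid is left: the ceiling needs 0.258 M dissolved, less than the 0.360 M charged. In this reckoning, twice the dissolution coefficient adds 3.4 percentage points of Q north-east and 0.88 points south-east. Twice the rate constant of the second step adds 14 points north-east and 5.1 points south-east. South-east is reckoned at 90.4% of the ceiling and north-east at 63.3%, so the ceiling, reckoned from the equilibrium constant and the solubility, weighs more south-east than north-east. This reckoning gives Q 53.2% south-east, ahead of J, and J 62.7% north-east, ahead of Q.

The forecast names Q at 54% south-east, “closing in on the cap”, and J at 62% north-east.

The flasks give Q at 53.7% south-east and J at 63.3% north-east. In north-east, half of the dissolution up to the end was done by 1.62 min, when Z was made 2.73 times faster than used up, each step taken net. At 6.00 min solid E still stood at 46.5% of its charge with [Z] at 0.119 M, while J + Z kept passing into Q + L. Left until 15 min, north-east counts 4.35 climb half-lives, which reckons J at 44.1%, and it holds J at 43.5%.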